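The earlier runs and the new flask stem from a simulated flask for substances that don't exist; the scatter is artificial.

Count the E.

in all of them: D 23 mM; Z 23 mM; G 3.4 mM; L 0.23 mM

| flask | E | temperature | remark | time |
|---|---|---|---|---|
| alpha | 46 mM | 90 °C | the very flask that is asked about, followed so far |  |
| eta | 23 mM | 75 °C | run made earlier |  |
| flask | 46.0 mM | 90 °C |  | 8.0 d |

| alpha: time / d | alpha: J / % | eta: time / d | eta: J / % |
|---|---|---|---|
| 0.417 | 46.0 | 0.500 | 27.5 |
| 0.625 | 50.9 | 1.67 | 39.8 |
| 1.04 | 54.3 | 2.50 | 43.3 |
| 1.67 | 58.7 | 4.00 | 44.3 |
| 3.00 | 63.6 | 6.00 | 46.2 |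
| 5.00 | 69.3 | 8.00 | 46.6 |

(scatter of a reading: 0.5 percentage points)

- ash: at 8.0 d add E, 50.0 % of the amount charged, then wait 15 d
- larch: at 8.0 d add G, 50.0 % of the amount charged, then wait 15 d
- birch: at 8.0 d take out 90 % of the J then present, then wait 15 d
- maple: change nothing and wait 15 d more
- elm: at 8.0 d raise the temperature by 25 K, then wait 15 d

- G is single-handed; D and Z are mirror images of each other, charged as a racemate, each of them at the stated concentration
- J taken out counts as made
- "the catalyst" is G with its forms; L is a second catalyst
- additions bring no volume worth counting

* J, in percent of the D and Z together first charged, at 8.0 d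
* the remedy with the largest gain of J, or "none" below 2 percentage points (ash / larch / birch / maple / elm / none)
* J present, with what was taken out counted in, in percent of the D and Z together first charged, after birch
* J present, with what was taken out counted in, in percent of the D and Z together first charged, after elm

In this flask D and Z are charged as a racemate, G is single-handed, and J comes from D. We treat E as a tank and assume one E per J, which makes E the limiting reagent of the eta run, whose E charge is less than its D and Z together. Our quantity is the E ceiling, the E charged over the D and Z together charged, 100 %. The eta run has a ceiling of 50.0 %, and its last reading is 46.6 %. So the payout, J over ceiling, reads 93.2 % there, with the scatter of that reading.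

Applied to this flask, that payout gives 93.2 %, which we take as an upper mark for the end. The eta run rose by 0.4 percentage points between its last two readings. Alpha's last two readings rose by 5.7 points in 2.00 d. Held to 8.0 d, that pace reaches 77.8 %. The rise is slowing, so our own reckoning is somewhat below that figure, and we would add E.

The forecast gives 75 % at 8.0 d, within 73 % to 77 %. It gives 88 % after birch and 90 % after elm, and it names ash: “That makes more E the best remedy”.

The flask gives 72.3 % and ash as the best remedy, with a gain of 17 points. Birch ends at 72.7 % and elm at 72.7 %, each a gain of 0.43 points, the same as maple's 0.43 points. The forecast stands 15 points too high on birch and 17 points too high on elm.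

    D + L ⇌ Z + L, rate k1*[L]*[D] forward; the back reaction follows from the equilibrium constant (k = 0.610 M⁻¹ min⁻¹, Ea = 83.0 kJ mol⁻¹)
    E + G + Z → G + X (k = 1.00 M⁻² min⁻¹, Ea = 59.0 kJ mol⁻¹)
    2 E → Q (k = 0.00530 M⁻¹ min⁻¹, Ea = 67.0 kJ mol⁻¹)
    E + G + D → G + J (k = 43.0 M⁻² min⁻¹, Ea = 44.0 kJ mol⁻¹)
    (constants at 90 °C)

At the start of this flask, E goes 6.9 times as fast by the step that makes J as by the reaction of two E to Q. Half of that side step's turnover up to 8.0 d is behind it by 0.371 d, and 87 % by 1.60 d. At 8.0 d this flask holds E at 0.450 % of its charge and Q at 4.54 mM, and its payout stands at 72.3 %. The neighbour with 12 mM of E has a ceiling of 26.1 %, holds E at 0 % and J at 24.8 %, and its payout stands at 94.9 %.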